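## Structural features

The target is a germacrane-type ten-membered carbocycle (C1–C10) with two oxygen heterocycles: a 3(2H)-furanone whose ring oxygen spans C3 and C10 (ring O, C3, C2, C1, C10), and a trans-fused α-methylene-γ-butyrolactone on C7–C8 (C7, C11, C12, O, C8; exocyclic C13). Five contiguous stereocentres run from C4 (methyl) through C5 (free hydroxyl), C6 (methacrylate) and C7 to C8 (lactone oxygen); the quaternary C10 (methyl, ring oxygen) is separated from them by C9. The fragile groups are the two Michael acceptors (methylene lactone, methacrylate), the ester next to a free hydroxyl (acyl migration), and C4–H, which is γ to the furanone carbonyl and can epimerise under base. C6–OH and C8–OH can both lactonise onto C12, and C5–OH and C6–OH must be told apart. The real difficulty is relative configuration across a medium ring, above all C4, which no later step can correct. The key step uses the 1,5 relationship between the C1 carbonyl and the C5–C6 unit: with C5=C6 in place of the diol the ring is a cyclodec-5-enone. That is the product of oxy-Cope expansion of the six-membered ring C1–C10–C9–C8–C7–C6 bearing an ethynyl group (C2, C3) on C1 and an E-propenyl group (C5, C4, methyl) on C6. C7, C8 and C10 are then set on a chair cyclohexane, and C4, C5 and C6 follow from the rearrangement geometry and one face-selective dihydroxylation.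

## Logic of the disconnections

30 ⇒ 28 + 29. The C6–O acyl bond is cut first because the methacrylate is the most sensitive group and should be introduced last. The forward acylation must distinguish C6–OH from C5–OH and leave the lactone alone.

28 ⇒ 27. Both C5–O and C6–O bonds are cut together. The diol is the syn adduct of an E alkene, so two stereocentres revert to the C5=C6 bond that the ring expansion delivers. The oxidant must choose the isolated alkene over two conjugated ones and attack the outer face.

27 ⇒ 24 ⇒ 23. The lactone C12–O8 bond is cut and C12 lowered to an allylic alcohol, with C13 kept as an alkene throughout. The lactone then comes from oxidation alone, avoiding enolate methylenation beside the acidic C4–H. Lactonisation is placed before C6–OH exists, so only C8–OH can close onto C12.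

23 ⇒ 22. The O–C3 bond of the furanone is cut, leaving an α'-hydroxy enone. The forward step is an oxidative closure of the C10 hydroxyl onto C3 that must spare the other alkenes.

22 ⇒ 19. C3–C4 is cut and C1–C6 reconnected: the ten-membered dienone becomes a 1-ethynyl-2-(E-propenyl)cyclohexanol. One stereocentre (C4) and the medium ring are traded for a chair cyclohexane. The forward step needs ethynyl and propenyl trans-diequatorial.

19 ⇒ 18 ⇒ 17 ⇒ 16 ⇒ 15. Silyl groups are removed and the C8 carbinol is traced through its epimer to a C8 ketone. A hydride cannot give the equatorial C8 alcohol directly because the axial C10 methyl blocks axial delivery, so the plan accepts the axial alcohol and inverts it.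

15 ⇒ 14 ⇒ 13. The C9–H bond is replaced by a C9–O bond of an epoxide across C9–C10, and the C8 ketone is masked as a ketal. The epoxide is kept this long because it steers the next disconnection. The forward opening must break C9–O only, which electron transfer from a C8 ketone ensures.

13 ⇒ 11 + 12. The C1–C2 bond is cut. The acetylide must enter trans to the C6 propenyl group, against the normal axial preference of small nucleophiles; the epoxide oxygen on the opposite face enforces this.

11 ⇒ 10 ⇒ 9 ⇒ 8. The E-propenyl group reverts to allyl and the C12 oxygen to the methyl of an isopropenyl group. The isomerisation must stop at the E-2-alkene; the chlorination must choose the 1,1-disubstituted alkene.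

8 ⇒ 7. The epoxide is cut to an α-methyl enone; the forward epoxidation must occur trans to the C7 substituent.

7 ⇒ 4 + 5. The C6–allyl bond is cut; enolate alkylation must occur trans to C7.

4 ⇒ 2 + 3. The C7–C11 bond is cut. This is the only enantio-determining step, and the nucleophile must choose the unsubstituted enone of a cross-conjugated dienone.

2 ⇒ 1. The ketal is traced to a para-alkoxyphenol.

## Other disconnections considered

Alternative 1: The cut is the C5–C6 bond. The seco-dialdehyde A1 already holds the furanone and the lactone, joined through C9; SmI2 would couple the two ketyls to give the bridged diol A2. In its favour, it is convergent and forms the ring and both carbinols in one step; on convergence and on delivering both oxygens with the ring it is the better of the two plans. Against it here, the diol needed is ring-trans, whereas chelated diketyl couplings in rings favour cis. The C6 aldehyde of A1 has the lactone oxygen β to it and can eliminate, and its C5 aldehyde sits beside the epimerisable C4. SmI2 can also cleave the α-alkoxy ketone of the furanone. A2 still needs methylenation by enolate chemistry next to C4–H and still needs C5/C6 differentiation. Mechanistically it relies on a radical coupling under little stereochemical constraint, whereas the chosen plan passes configuration through a chair transition state; step count would be similar once A1 is assembled.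

Alternative 2: The cut is the C7–C11 bond. Rh2(OAc)4 would convert the diazophosphonoacetate A3 into a carbenoid that inserts into C7–H to give the phosphono lactone A4, and a Horner–Wadsworth–Emmons reaction with formaldehyde would then install C13. Its methylene introduction under carbonate base is milder than enolate chemistry and the lactone is built last; on these points it equals the chosen plan. Against it, the carbenoid reaches C9–H as easily as C7–H through a five-membered transition state, and C7–H is deactivated by the C6 ester. The methacrylate and furanone alkenes invite cyclopropanation. It does not address the ten-membered ring, so it adds steps to a separate ring synthesis rather than saving any.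

Alternative 3: The cut is the O–C3 bond together with the C10–methyl bond. PtCl2 would activate the ring alkyne of ketol A5; the C10 carbonyl oxygen attacks C3 and the methyl shifts from C1 to C10, giving A6, the C5 silyl ether of the target. It forms the furanone and the quaternary C10 in one redox-neutral step, which is better than the oxidative palladium closure used here. Against it, A5 is a ten-membered cycloalkyne with a tertiary carbinol of fixed configuration at C1, since the shift is suprafacial. Making that strained ring is the real problem and is left unsolved. Divalent platinum can also engage the enyne relationships with the methacrylate and methylene lactone. Step economy would be comparable only if a short macrocyclisation to A5 existed.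

Key step: step 15

Remark: atom numbers C1–C13 are those of the carbocycle and lactone of 30 and are used for every intermediate.
Remark: the facial sense of step 2 is assigned by the usual model for rhodium/BINAP additions to cyclohexenones; the antipodal ligand would be used should the ketal reverse it.
Remark: 1, 3, 5, 12 and 29 are taken as catalogue chemicals.

## Route

Step 1
Reactants: 1 4-methoxy-2-methylphenol
Product: 2 4,4-dimethoxy-2-methylcyclohexa-2,5-dien-1-one
Conditions: PhI(OAc)2, MeOH, 0 °C
Reagents that add atoms: methanol (CO)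
Why: Oxidative dearomatisation of a para-alkoxyphenol in methanol gives the quinone monoketal; the free carbonyl (C1) is next to the methyl-bearing C10 and C8 is masked.

Step 2
Reactants: 2 4,4-dimethoxy-2-methylcyclohexa-2,5-dien-1-one; 3 potassium isopropenyltrifluoroborate
Product: 4 (R)-4,4-dimethoxy-2-methyl-5-(prop-1-en-2-yl)cyclohex-2-en-1-one
Conditions: [Rh(cod)2]BF4 (3 mol %), (R)-BINAP, Et3N, toluene–H2O, 25 °C
Reagents that add atoms: none
Why: Hayashi–Miyaura reaction: the alkenylrhodium species should add to the unsubstituted enone because α-methyl enones are poor acceptors, and the ligand sets C7; the isopropenyl group brings C11, C12 and C13 in one piece.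

Step 3
Reactants: 4 (R)-4,4-dimethoxy-2-methyl-5-(prop-1-en-2-yl)cyclohex-2-en-1-one; 5 allyl bromide
Product: 7 (5R,6S)-6-allyl-4,4-dimethoxy-2-methyl-5-(prop-1-en-2-yl)cyclohex-2-en-1-one, via lithium dienolate 6 (not isolated)
Conditions: LiN(i-Pr)2, THF, −78 °C; then 5, −78 → −20 °C
Reagents that add atoms: none
Why: Kinetic α'-deprotonation is the only enolisation open (C8 has no hydrogen); alkylation of the cross-conjugated enolate should occur trans to the C7 isopropenyl group, as with carvone, setting C6.

Step 4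
Reactants: 7 (5R,6S)-6-allyl-4,4-dimethoxy-2-methyl-5-(prop-1-en-2-yl)cyclohex-2-en-1-one
Product: 8 (1R,3S,4R,6S)-3-allyl-5,5-dimethoxy-1-methyl-4-(prop-1-en-2-yl)-7-oxabicyclo[4.1.0]heptan-2-one
Conditions: 30% H2O2, NaOH (cat.), MeOH, 0 °C
Reagents that add atoms: hydrogen peroxide (OO)
Why: Weitz–Scheffer epoxidation touches only the enone; hydroperoxide should attack C9 axially on the face opposite the pseudo-equatorial C7 substituent, as with carvone, placing the C10 oxygen cis to the future C8 oxygen.

Step 5
Reactants: 8 (1R,3S,4R,6S)-3-allyl-5,5-dimethoxy-1-methyl-4-(prop-1-en-2-yl)-7-oxabicyclo[4.1.0]heptan-2-one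
Product: 9 (1R,3S,4R,6S)-3-allyl-4-(3-chloroprop-1-en-2-yl)-5,5-dimethoxy-1-methyl-7-oxabicyclo[4.1.0]heptan-2-one
Conditions: Ca(OCl)2, CO2 (solid), CH2Cl2–H2O, 0 °C
Reagents that add atoms: calcium hypochlorite ([Ca+2].[O-]Cl.[O-]Cl)
Why: Ene-type allylic chlorination by hypochlorous acid is much faster for the 1,1-disubstituted alkene than for the monosubstituted allyl group and shifts the double bond, giving the 2-(chloromethyl)vinyl unit (C12–Cl, C11=C13).

Step 6
Reactants: 9 (1R,3S,4R,6S)-3-allyl-4-(3-chloroprop-1-en-2-yl)-5,5-dimethoxy-1-methyl-7-oxabicyclo[4.1.0]heptan-2-one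
Product: 10 2-[(1R,3S,4R,6S)-3-allyl-5,5-dimethoxy-1-methyl-2-oxo-7-oxabicyclo[4.1.0]heptan-4-yl]prop-2-en-1-yl acetate
Conditions: KOAc, Bu4NI (cat.), DMF, 50 °C
Reagents that add atoms: potassium acetate (CC(=O)[O-].[K+])
Why: SN2 displacement of a primary allylic chloride by acetate (direct and allylic attack give the same product) installs the C12 oxygen in a form that survives the next five steps.

Step 7
Reactants: 10 2-[(1R,3S,4R,6S)-3-allyl-5,5-dimethoxy-1-methyl-2-oxo-7-oxabicyclo[4.1.0]heptan-4-yl]prop-2-en-1-yl acetate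
Product: 11 2-[(1R,3S,4R,6S)-5,5-dimethoxy-1-methyl-2-oxo-3-[(E)-prop-1-en-1-yl]-7-oxabicyclo[4.1.0]heptan-4-yl]prop-2-en-1-yl acetate
Conditions: [Ir(cod)(PMePh2)2]PF6 (2 mol %, activated with H2), THF, 25 °C
Reagents that add atoms: none
Why: Iridium hydride-catalysed one-position alkene isomerisation converts a terminal allyl group into the E-propenyl group under neutral conditions; the hindered 1,1-disubstituted alkene should not react, and without base the new alkene should not move into conjugation.

Step 8
Reactants: 11 2-[(1R,3S,4R,6S)-5,5-dimethoxy-1-methyl-2-oxo-3-[(E)-prop-1-en-1-yl]-7-oxabicyclo[4.1.0]heptan-4-yl]prop-2-en-1-yl acetate; 12 ethynylmagnesium bromide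
Product: 13 2-[(1R,2R,3S,4R,6S)-2-ethynyl-2-hydroxy-5,5-dimethoxy-1-methyl-3-[(E)-prop-1-en-1-yl]-7-oxabicyclo[4.1.0]heptan-4-yl]prop-2-en-1-yl acetate
Conditions: CeCl3, THF, −78 °C; then aq. NH4Cl
Reagents that add atoms: none
Why: Organocerium 1,2-addition to an α,β-epoxy ketone: the nucleophile should enter anti to the epoxide C–O bond (Felkin–Anh) and anti to the C6 propenyl group, giving the C1 hydroxyl cis to the epoxide and the ethynyl group trans to the propenyl group. The weakly basic cerium reagent should spare the acetate and the acidic C6–H.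

Step 9
Reactants: 13 2-[(1R,2R,3S,4R,6S)-2-ethynyl-2-hydroxy-5,5-dimethoxy-1-methyl-3-[(E)-prop-1-en-1-yl]-7-oxabicyclo[4.1.0]heptan-4-yl]prop-2-en-1-yl acetate
Product: 14 2-[(1S,3R,4S,5R,6R)-5-ethynyl-5-hydroxy-6-methyl-2-oxo-4-[(E)-prop-1-en-1-yl]-7-oxabicyclo[4.1.0]heptan-3-yl]prop-2-en-1-yl acetate
Conditions: pyridinium 4-toluenesulfonate, acetone–H2O, 40 °C
Reagents that add atoms: water (O)
Why: Buffered-acid hydrolysis of a dimethyl ketal unmasks the C8 ketone; the weak acid should leave the epoxide and the tertiary propargylic alcohol intact.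

Step 10
Reactants: 14 2-[(1S,3R,4S,5R,6R)-5-ethynyl-5-hydroxy-6-methyl-2-oxo-4-[(E)-prop-1-en-1-yl]-7-oxabicyclo[4.1.0]heptan-3-yl]prop-2-en-1-yl acetate
Product: 15 2-[(1R,2S,3R,4R)-3-ethynyl-3,4-dihydroxy-4-methyl-6-oxo-2-[(E)-prop-1-en-1-yl]cyclohexyl]prop-2-en-1-yl acetate
Conditions: SmI2 (2.2 equiv), THF–MeOH, −78 °C
Reagents that add atoms: none
Why: Reductive opening of an α,β-epoxy ketone: two single-electron transfers to the C8 carbonyl cleave the adjacent C9–O bond and leave the C10 oxygen with its configuration. Unlike hydride opening, this does not follow the Fürst–Plattner preference that would direct attack to C10.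

Step 11
Reactants: 15 2-[(1R,2S,3R,4R)-3-ethynyl-3,4-dihydroxy-4-methyl-6-oxo-2-[(E)-prop-1-en-1-yl]cyclohexyl]prop-2-en-1-yl acetate
Product: 16 2-[(1R,2S,3R,4R,6R)-3-ethynyl-3,4,6-trihydroxy-4-methyl-2-[(E)-prop-1-en-1-yl]cyclohexyl]prop-2-en-1-yl acetate
Conditions: LiBH(s-Bu)3, THF, −78 °C; then aq. NH4Cl
Reagents that add atoms: none
Why: In the locked chair the axial C10 methyl shields the axial trajectory at C8, so the bulky hydride should attack equatorially and give the axial alcohol cleanly; this predictable outcome is then inverted.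

Step 12
Reactants: 16 2-[(1R,2S,3R,4R,6R)-3-ethynyl-3,4,6-trihydroxy-4-methyl-2-[(E)-prop-1-en-1-yl]cyclohexyl]prop-2-en-1-yl acetate
Product: 17 (1S,2R,3S,4R,5R)-2-[3-(acetyloxy)prop-1-en-2-yl]-4-ethynyl-4,5-dihydroxy-5-methyl-3-[(E)-prop-1-en-1-yl]cyclohexyl 4-nitrobenzoate
Conditions: PPh3, DIAD, 4-nitrobenzoic acid, toluene, 0 → 25 °C
Reagents that add atoms: 4-nitrobenzoic acid (O=C(O)c1ccc(cc1)[N+](=O)[O-])
Why: Mitsunobu reaction: SN2 displacement of the activated axial alcohol inverts C8 to the equatorial ester, trans to the C7 substituent; the tertiary hydroxyls do not react.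

Step 13
Reactants: 17 (1S,2R,3S,4R,5R)-2-[3-(acetyloxy)prop-1-en-2-yl]-4-ethynyl-4,5-dihydroxy-5-methyl-3-[(E)-prop-1-en-1-yl]cyclohexyl 4-nitrobenzoate
Product: 18 (1R,2R,4S,5R,6S)-1-ethynyl-5-(3-hydroxyprop-1-en-2-yl)-2-methyl-6-[(E)-prop-1-en-1-yl]cyclohexane-1,2,4-triol
Conditions: K2CO3, MeOH, 25 °C
Reagents that add atoms: none
Why: Transesterification removes both the nitrobenzoate and the acetate in one operation without touching a stereocentre.

Step 14
Reactants: 18 (1R,2R,4S,5R,6S)-1-ethynyl-5-(3-hydroxyprop-1-en-2-yl)-2-methyl-6-[(E)-prop-1-en-1-yl]cyclohexane-1,2,4-triol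
Product: 19 (1R,2R,4S,5R,6S)-4-[(tert-butyldimethylsilyl)oxy]-5-{3-[(tert-butyldimethylsilyl)oxy]prop-1-en-2-yl}-1-ethynyl-2-methyl-6-[(E)-prop-1-en-1-yl]cyclohexane-1,2-diol
Conditions: TBSCl, imidazole, DMF, 25 °C
Reagents that add atoms: tert-butyldimethylsilyl chloride (CC(C)(C)[Si](C)(C)Cl)
Why: Silyl chloride with imidazole protects the primary and secondary hydroxyls and leaves the two tertiary ones free, so the alkoxides formed in the next step are the C1 one needed and its C10 neighbour.

Step 15
Reactants: 19 (1R,2R,4S,5R,6S)-4-[(tert-butyldimethylsilyl)oxy]-5-{3-[(tert-butyldimethylsilyl)oxy]prop-1-en-2-yl}-1-ethynyl-2-methyl-6-[(E)-prop-1-en-1-yl]cyclohexane-1,2-diol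
Product: 22 (2Z,4S,5E,7R,8S,10R)-8-[(tert-butyldimethylsilyl)oxy]-7-{3-[(tert-butyldimethylsilyl)oxy]prop-1-en-2-yl}-10-hydroxy-4,10-dimethylcyclodeca-2,5-dien-1-one, via dipotassium dialkoxide 20 (not isolated), via dipotassium allenolate 21 (not isolated)
Conditions: KH (2.2 equiv), 18-crown-6, THF, 0 → 25 °C; then cannulated into AcOH–THF at −78 °C
Reagents that add atoms: none
Why: KH removes both hydroxyl protons; in 20 the C1 alkoxide weakens the C1–C6 bond and a [3,3] shift joins C3 to C4 as C1–C6 breaks, the C10 alkoxide being a spectator. The closest known reaction type is the anionic oxy-Cope ring expansion of 1-alkynyl-2-alkenylcyclohexanols to cyclodeca-2,5-dienones through cyclic allenolates. No ring is closed by cyclisation: the six-membered ring is enlarged by four atoms to the ten-membered ring. The only new stereocentre, C4, is set by the chair-like array C3–C2–C1–C6–C5–C4 in which C1–C10 and C6–C7 are equatorial and the methyl of the E-propenyl group is equatorial; this relays the C6 configuration to 4S and makes C5=C6 E. The step therefore needs ethynyl and propenyl trans-diequatorial on a locked chair, which the C1 configuration from step 8 and the equatorial C7 and C8 substituents secure. Kinetic protonation of allenolate 21 at C2 on the side away from C4 should give the Z enone, and the cold inverse quench into acid is meant to prevent alkene migration, C4 epimerisation through the dienolate and conjugate closure of the C10 alkoxide.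

Step 16
Reactants: 22 (2Z,4S,5E,7R,8S,10R)-8-[(tert-butyldimethylsilyl)oxy]-7-{3-[(tert-butyldimethylsilyl)oxy]prop-1-en-2-yl}-10-hydroxy-4,10-dimethylcyclodeca-2,5-dien-1-one
Product: 23 (4S,5E,7R,8S,10R)-8-[(tert-butyldimethylsilyl)oxy]-7-{3-[(tert-butyldimethylsilyl)oxy]prop-1-en-2-yl}-4,10-dimethyl-3,10-epoxycyclodeca-2,5-dien-1-one
Conditions: PdCl2(MeCN)2 (10 mol %), 1,4-benzoquinone, Na2HPO4, THF, 25 °C
Reagents that add atoms: none
Why: Wacker-type oxidative cyclisation of an α'-hydroxy enone: divalent palladium activates C2=C3, the C10 hydroxyl adds to C3 across the ring, and β-hydride elimination restores C2=C3 as the furanone. Closing it now removes the ketone electrophile and the acidic doubly allylic C4–H before any further handling.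

Step 17
Reactants: 23 (4S,5E,7R,8S,10R)-8-[(tert-butyldimethylsilyl)oxy]-7-{3-[(tert-butyldimethylsilyl)oxy]prop-1-en-2-yl}-4,10-dimethyl-3,10-epoxycyclodeca-2,5-dien-1-one
Product: 24 (4S,5E,7R,8S,10R)-8-hydroxy-7-(3-hydroxyprop-1-en-2-yl)-4,10-dimethyl-3,10-epoxycyclodeca-2,5-dien-1-one
Conditions: HF·pyridine, pyridine, THF, 0 → 25 °C
Reagents that add atoms: none
Why: Buffered fluoride cleaves both silyl ethers under weakly acidic conditions, so C4–H is not exposed to base.

Step 18
Reactants: 24 (4S,5E,7R,8S,10R)-8-hydroxy-7-(3-hydroxyprop-1-en-2-yl)-4,10-dimethyl-3,10-epoxycyclodeca-2,5-dien-1-one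
Product: 27 (4S,5E,7R,8S,10R)-3,10-epoxy-1-oxogermacra-2,5,11(13)-trien-12,8-olide, via hydroxy enal 25 (not isolated), via lactol 26 (not isolated)
Conditions: MnO2 (activated, excess), CH2Cl2, 25 °C
Reagents that add atoms: none
Why: MnO2 oxidises only the allylic primary alcohol; the enal is captured by the C8 hydroxyl as a lactol, which is oxidised further to the α-methylene lactone. C8–OH is the only hydroxyl available, so the 12,8 ring fusion is unambiguous and no base is needed.

Step 19
Reactants: 27 (4S,5E,7R,8S,10R)-3,10-epoxy-1-oxogermacra-2,5,11(13)-trien-12,8-olide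
Product: 28 (4S,5S,6S,7S,8S,10R)-3,10-epoxy-5,6-dihydroxy-1-oxogermacra-2,11(13)-dien-12,8-olide
Conditions: OsO4 (5 mol %), N-methylmorpholine N-oxide, acetone–H2O, 0 °C
Reagents that add atoms: N-methylmorpholine N-oxide (C[N+]1([O-])CCOCC1); water (O)
Why: Syn dihydroxylation of the E alkene gives the threo diol; the electrophilic oxidant should prefer the isolated alkene over the methylene lactone and the furanone alkene. With H4 and H7 in the alkene plane (allylic 1,3-strain) C3 and C8 lie on the inner face, so attack on the outer face, between the C4 methyl and C11, gives 5S,6S (the 7S label reflects a priority change, not a change at C7).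

Step 20
Reactants: 28 (4S,5S,6S,7S,8S,10R)-3,10-epoxy-5,6-dihydroxy-1-oxogermacra-2,11(13)-dien-12,8-olide; 29 methacrylic anhydride
Product: 30 (4S,5S,6S,7R,8S,10R)-3,10-epoxy-5-hydroxy-6-(2-methylprop-2-enoyloxy)-1-oxogermacra-2,11(13)-dien-12,8-olide
Conditions: DMAP (cat.), Et3N, CH2Cl2, −20 °C
Reagents that add atoms: none
Why: Nucleophile-catalysed acylation with one equivalent of anhydride at low temperature should give the monoester. C5–OH is flanked by the methyl-bearing C4 and can hydrogen-bond to the furanone oxygen, so C6–OH is expected to react first, but this is the least secure selectivity of the endgame.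

## Compound list

1 | 4-methoxy-2-methylphenol | Cc1cc(OC)ccc1O | starting material
2 | 4,4-dimethoxy-2-methylcyclohexa-2,5-dien-1-one | CC1=CC(OC)(OC)C=CC1=O | intermediate
3 | potassium isopropenyltrifluoroborate | C=C(C)[B-](F)(F)F.[K+] | starting material
4 | (R)-4,4-dimethoxy-2-methyl-5-(prop-1-en-2-yl)cyclohex-2-en-1-one | O=C1C(C)=CC(OC)(OC)[C@@H](C(C)=C)C1 | intermediate
5 | allyl bromide | C=CCBr | starting material
6 | lithium dienolate of 4 (C1–O–Li, C1=C6, C9=C10) | CC1=CC(OC)(OC)[C@@H](C(C)=C)C=C1O[Li] | intermediate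
7 | (5R,6S)-6-allyl-4,4-dimethoxy-2-methyl-5-(prop-1-en-2-yl)cyclohex-2-en-1-one | O=C1C(C)=CC(OC)(OC)[C@@H](C(C)=C)[C@@H]1CC=C | intermediate
8 | (1R,3S,4R,6S)-3-allyl-5,5-dimethoxy-1-methyl-4-(prop-1-en-2-yl)-7-oxabicyclo[4.1.0]heptan-2-one | O=C1[C@]2(C)O[C@@H]2C(OC)(OC)[C@@H](C(C)=C)[C@@H]1CC=C | intermediate
9 | (1R,3S,4R,6S)-3-allyl-4-(3-chloroprop-1-en-2-yl)-5,5-dimethoxy-1-methyl-7-oxabicyclo[4.1.0]heptan-2-one | O=C1[C@]2(C)O[C@@H]2C(OC)(OC)[C@@H](C(CCl)=C)[C@@H]1CC=C | intermediate
10 | 2-[(1R,3S,4R,6S)-3-allyl-5,5-dimethoxy-1-methyl-2-oxo-7-oxabicyclo[4.1.0]heptan-4-yl]prop-2-en-1-yl acetate | O=C1[C@]2(C)O[C@@H]2C(OC)(OC)[C@@H](C(COC(C)=O)=C)[C@@H]1CC=C | intermediate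
11 | 2-[(1R,3S,4R,6S)-5,5-dimethoxy-1-methyl-2-oxo-3-[(E)-prop-1-en-1-yl]-7-oxabicyclo[4.1.0]heptan-4-yl]prop-2-en-1-yl acetate | O=C1[C@]2(C)O[C@@H]2C(OC)(OC)[C@@H](C(COC(C)=O)=C)[C@@H]1/C=C/C | intermediate
12 | ethynylmagnesium bromide | C#C[Mg]Br | starting material
13 | 2-[(1R,2R,3S,4R,6S)-2-ethynyl-2-hydroxy-5,5-dimethoxy-1-methyl-3-[(E)-prop-1-en-1-yl]-7-oxabicyclo[4.1.0]heptan-4-yl]prop-2-en-1-yl acetate | C#C[C@@]1(O)[C@]2(C)O[C@@H]2C(OC)(OC)[C@@H](C(COC(C)=O)=C)[C@@H]1/C=C/C | intermediate
14 | 2-[(1S,3R,4S,5R,6R)-5-ethynyl-5-hydroxy-6-methyl-2-oxo-4-[(E)-prop-1-en-1-yl]-7-oxabicyclo[4.1.0]heptan-3-yl]prop-2-en-1-yl acetate | C#C[C@@]1(O)[C@]2(C)O[C@@H]2C(=O)[C@@H](C(COC(C)=O)=C)[C@@H]1/C=C/C | intermediate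
15 | 2-[(1R,2S,3R,4R)-3-ethynyl-3,4-dihydroxy-4-methyl-6-oxo-2-[(E)-prop-1-en-1-yl]cyclohexyl]prop-2-en-1-yl acetate | C#C[C@@]1(O)[C@](C)(O)CC(=O)[C@@H](C(COC(C)=O)=C)[C@@H]1/C=C/C | intermediate
16 | 2-[(1R,2S,3R,4R,6R)-3-ethynyl-3,4,6-trihydroxy-4-methyl-2-[(E)-prop-1-en-1-yl]cyclohexyl]prop-2-en-1-yl acetate | C#C[C@@]1(O)[C@](C)(O)C[C@@H](O)[C@@H](C(COC(C)=O)=C)[C@@H]1/C=C/C | intermediate
17 | (1S,2R,3S,4R,5R)-2-[3-(acetyloxy)prop-1-en-2-yl]-4-ethynyl-4,5-dihydroxy-5-methyl-3-[(E)-prop-1-en-1-yl]cyclohexyl 4-nitrobenzoate | C#C[C@@]1(O)[C@](C)(O)C[C@H](OC(=O)c2ccc(cc2)[N+](=O)[O-])[C@@H](C(COC(C)=O)=C)[C@@H]1/C=C/C | intermediate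
18 | (1R,2R,4S,5R,6S)-1-ethynyl-5-(3-hydroxyprop-1-en-2-yl)-2-methyl-6-[(E)-prop-1-en-1-yl]cyclohexane-1,2,4-triol | C#C[C@@]1(O)[C@](C)(O)C[C@H](O)[C@@H](C(CO)=C)[C@@H]1/C=C/C | intermediate
19 | (1R,2R,4S,5R,6S)-4-[(tert-butyldimethylsilyl)oxy]-5-{3-[(tert-butyldimethylsilyl)oxy]prop-1-en-2-yl}-1-ethynyl-2-methyl-6-[(E)-prop-1-en-1-yl]cyclohexane-1,2-diol | C#C[C@@]1(O)[C@](C)(O)C[C@H](O[Si](C)(C)C(C)(C)C)[C@@H](C(=C)CO[Si](C)(C)C(C)(C)C)[C@@H]1/C=C/C | intermediate
20 | dipotassium 1,2-dialkoxide of 19 | C#C[C@@]1([O-])[C@](C)([O-])C[C@H](O[Si](C)(C)C(C)(C)C)[C@@H](C(=C)CO[Si](C)(C)C(C)(C)C)[C@@H]1/C=C/C.[K+].[K+] | intermediate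
21 | dipotassium allenolate (C1 oxido-allene C1=C2=C3 plus C10 alkoxide; allene axis not specified) | [O-]C1=C=C[C@@H](C)/C=C/[C@H](C(=C)CO[Si](C)(C)C(C)(C)C)[C@@H](O[Si](C)(C)C(C)(C)C)C[C@@]1(C)[O-].[K+].[K+] | intermediate
22 | (2Z,4S,5E,7R,8S,10R)-8-[(tert-butyldimethylsilyl)oxy]-7-{3-[(tert-butyldimethylsilyl)oxy]prop-1-en-2-yl}-10-hydroxy-4,10-dimethylcyclodeca-2,5-dien-1-one | O[C@]1(C)C[C@H](O[Si](C)(C)C(C)(C)C)[C@@H](C(=C)CO[Si](C)(C)C(C)(C)C)/C=C/[C@H](C)/C=C\C1=O | intermediate
23 | (4S,5E,7R,8S,10R)-8-[(tert-butyldimethylsilyl)oxy]-7-{3-[(tert-butyldimethylsilyl)oxy]prop-1-en-2-yl}-4,10-dimethyl-3,10-epoxycyclodeca-2,5-dien-1-one | C[C@H]1/C=C/[C@H](C(=C)CO[Si](C)(C)C(C)(C)C)[C@@H](O[Si](C)(C)C(C)(C)C)C[C@@]2(C)OC1=CC2=O | intermediate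
24 | (4S,5E,7R,8S,10R)-8-hydroxy-7-(3-hydroxyprop-1-en-2-yl)-4,10-dimethyl-3,10-epoxycyclodeca-2,5-dien-1-one | C[C@H]1/C=C/[C@H](C(=C)CO)[C@@H](O)C[C@@]2(C)OC1=CC2=O | intermediate
25 | hydroxy enal (C12 aldehyde of 24) | C[C@H]1/C=C/[C@H](C(=C)C=O)[C@@H](O)C[C@@]2(C)OC1=CC2=O | intermediate
26 | lactol (C12 hemiacetal closed onto the C8 oxygen; C12 not specified) | C[C@H]1/C=C/[C@@H]3C(=C)C(O)O[C@H]3C[C@@]2(C)OC1=CC2=O | intermediate
27 | (4S,5E,7R,8S,10R)-3,10-epoxy-1-oxogermacra-2,5,11(13)-trien-12,8-olide | C[C@H]1/C=C/[C@@H]3C(=C)C(=O)O[C@H]3C[C@@]2(C)OC1=CC2=O | intermediate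
28 | (4S,5S,6S,7S,8S,10R)-3,10-epoxy-5,6-dihydroxy-1-oxogermacra-2,11(13)-dien-12,8-olide | O[C@@H]1[C@@H](O)[C@H](C)C2=CC(=O)[C@@](C)(C[C@@H]3OC(=O)C(=C)[C@@H]13)O2 | intermediate
29 | methacrylic anhydride | CC(=C)C(=O)OC(=O)C(C)=C | starting material
30 | (4S,5S,6S,7R,8S,10R)-3,10-epoxy-5-hydroxy-6-(2-methylprop-2-enoyloxy)-1-oxogermacra-2,11(13)-dien-12,8-olide (CNP0195404.1) | C=C(C)C(=O)O[C@@H]1[C@@H](O)[C@H](C)C2=CC(=O)[C@@](C)(C[C@@H]3OC(=O)C(=C)[C@@H]13)O2 | target

## Step count and least certain steps

Total: 20 steps. Longest linear sequence: 20 steps from 1 (3, 5, 12 and 29 are purchased).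

Step 15 (key step). The most likely failures are loss of acetylide from the tertiary propargylic alkoxide (retro-addition), retardation of the shift by ion pairing with the neighbouring C10 alkoxide, and, at the quench, conjugate closure of the C10 oxygen or C4 epimerisation through the dienolate. The fallback rearranges a mono-alkoxide. Starting from 19, the less hindered equatorial C10 hydroxyl is silylated (Et3SiOTf, 2,6-lutidine, −78 °C) to the C10 triethylsilyl ether of 19, F1. KH/18-crown-6 then gives the silylated dienone, the C10 triethylsilyl ether of 22, F2. Pyridinium 4-toluenesulfonate in MeOH frees the tertiary hydroxyl and rejoins the route at 22.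

Step 8. The most likely failure is deprotonation at C6 of the β,γ-unsaturated ketone (epimerisation or conjugation) competing with addition; loss of facial control through chelation of the epoxide oxygen is the second concern. The fallback adds the alkyne before the alkene is moved. Starting from 10, LiC≡CSiMe3/CeCl3 gives the silylalkynyl carbinol with the allyl group intact, F3. The iridium isomerisation of step 7 then gives the E-propenyl silylalkyne, F4. Bu4NF buffered with AcOH removes the C-silyl group and rejoins the route at 13.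

Step 12. The most likely failures are elimination from the activated axial alcohol toward C7 or C9 and transannular capture by the axial C1 hydroxyl. The fallback is a sulfonate displacement with a small oxygen nucleophile. Starting from 16, Tf2O/pyridine at −30 °C gives the axial C8 triflate, F5. KNO2 in DMF displaces it with inversion, and the nitrite ester hydrolyses on work-up to the equatorial C8 alcohol with the acetate intact, F6. The conditions of step 13 then give 18.

Step 16. The most likely failures are palladium hydride-mediated migration of the skipped C5=C6 alkene and slow attack of a tertiary alcohol. The fallback separates ring closure from oxidation. Starting from 22, catalytic DBU at 0 °C effects conjugate closure to the saturated furanone (C2 methylene, C3 ether), F7. LiN(i-Pr)2 then PhSeCl gives the C2 phenylselenide, F8. H2O2/pyridine triggers selenoxide elimination toward C3 and rejoins the route at 23.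

Step 20. The most likely failures are acylation at C5 instead of C6, double acylation, and acyl migration. If C5–OH proves the more reactive, the fallback uses that order. Starting from 28, Et3SiCl/imidazole at −20 °C gives the C5 triethylsilyl ether, F9. Methacrylic anhydride/DMAP then acylates C6 to the C5 silyl ether of the target, F10. HF·pyridine gives 30.

## Further compounds

F1 | step 15 | C10 triethylsilyl ether of 19 | C#C[C@@]1(O)[C@](C)(O[Si](CC)(CC)CC)C[C@H](O[Si](C)(C)C(C)(C)C)[C@@H](C(=C)CO[Si](C)(C)C(C)(C)C)[C@@H]1/C=C/C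
F2 | step 15 | C10 triethylsilyl ether of 22 | CC[Si](CC)(CC)O[C@]1(C)C[C@H](O[Si](C)(C)C(C)(C)C)[C@@H](C(=C)CO[Si](C)(C)C(C)(C)C)/C=C/[C@H](C)/C=C\C1=O
F3 | step 8 | (trimethylsilyl)ethynyl carbinol from 10 (allyl group intact) | C[Si](C)(C)C#C[C@@]1(O)[C@]2(C)O[C@@H]2C(OC)(OC)[C@@H](C(COC(C)=O)=C)[C@@H]1CC=C
F4 | step 8 | C-trimethylsilyl derivative of 13 | C[Si](C)(C)C#C[C@@]1(O)[C@]2(C)O[C@@H]2C(OC)(OC)[C@@H](C(COC(C)=O)=C)[C@@H]1/C=C/C
F5 | step 12 | C8 trifluoromethanesulfonate of 16 | C#C[C@@]1(O)[C@](C)(O)C[C@@H](OS(=O)(=O)C(F)(F)F)[C@@H](C(COC(C)=O)=C)[C@@H]1/C=C/C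
F6 | step 12 | C8 epimer of 16 (equatorial C8 hydroxyl, acetate intact) | C#C[C@@]1(O)[C@](C)(O)C[C@H](O)[C@@H](C(COC(C)=O)=C)[C@@H]1/C=C/C
F7 | step 16 | 2,3-dihydro derivative of 23 (C3 configuration not specified) | C[C@H]1/C=C/[C@H](C(=C)CO[Si](C)(C)C(C)(C)C)[C@@H](O[Si](C)(C)C(C)(C)C)C[C@@]2(C)OC1CC2=O
F8 | step 16 | C2 phenylselenide of F7 (C2 and C3 not specified) | C[C@H]1/C=C/[C@H](C(=C)CO[Si](C)(C)C(C)(C)C)[C@@H](O[Si](C)(C)C(C)(C)C)C[C@@]2(C)OC1C([Se]c1ccccc1)C2=O
F9 | step 20 | C5 triethylsilyl ether of 28 | O[C@@H]1[C@@H](O[Si](CC)(CC)CC)[C@H](C)C2=CC(=O)[C@@](C)(C[C@@H]3OC(=O)C(=C)[C@@H]13)O2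
F10 | step 20 | C5 triethylsilyl ether of 30 | C=C(C)C(=O)O[C@@H]1[C@@H](O[Si](CC)(CC)CC)[C@H](C)C2=CC(=O)[C@@](C)(C[C@@H]3OC(=O)C(=C)[C@@H]13)O2
A1 | alternative 1 | seco-5,6-dialdehyde with furanone and saturated lactone in place | O=C[C@H](C)C1=CC(=O)[C@@](C)(C[C@@H]2OC(=O)C[C@H]2C=O)O1
A2 | alternative 1 | bridged 5,6-diol lacking the lactone methylene | O[C@@H]1[C@@H](O)[C@H](C)C2=CC(=O)[C@@](C)(C[C@@H]3OC(=O)C[C@@H]13)O2
A3 | alternative 2 | C8 diazophosphonoacetate with C7 methylene, C6 methacrylate and C5 silyl ether | C=C(C)C(=O)O[C@@H]1[C@@H](O[Si](C)(C)C(C)(C)C)[C@H](C)C2=CC(=O)[C@@](C)(C[C@H](OC(=O)C(=[N+]=[N-])P(=O)(OCC)OCC)C1)O2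
A4 | alternative 2 | α-phosphono lactone (one C11 epimer drawn) | C=C(C)C(=O)O[C@@H]1[C@@H](O[Si](C)(C)C(C)(C)C)[C@H](C)C2=CC(=O)[C@@](C)(C[C@@H]3OC(=O)[C@H](P(=O)(OCC)OCC)[C@@H]13)O2
A5 | alternative 3 | ten-membered alkynyl ketol (C10 ketone, C1 methyl carbinol, C2≡C3) | C=C(C)C(=O)O[C@@H]1[C@@H](O[Si](C)(C)C(C)(C)C)[C@H](C)C#C[C@@](C)(O)C(=O)C[C@@H]2OC(=O)C(=C)[C@@H]12
A6 | alternative 3 | C5 tert-butyldimethylsilyl ether of 30 | C=C(C)C(=O)O[C@@H]1[C@@H](O[Si](C)(C)C(C)(C)C)[C@H](C)C2=CC(=O)[C@@](C)(C[C@@H]3OC(=O)C(=C)[C@@H]13)O2
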